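The vessel takes equal charges of first and second end groups in both flasks asked about, so I assumed one second-order step and reckoned with one fraction left for both groups.

| flask | first end groups | second end groups | temperature | remark | time |
|---|---|---|---|---|---|
| zeta | 0.80 M (fed, over 50 min) | 1.1 M | 65 °C | run made earlier; the fed solution adds 0.50 times the starting volume |  |
| delta | 0.80 M (fed, over 50 min) | 1.8 M | 85 °C | run made earlier; the fed solution adds 0.50 times the starting volume |  |
| beta | 1.6 M (fed, over 50 min) | 0.80 M | 65 °C | run made earlier; the fed solution adds 0.50 times the starting volume |  |
| east | 0.80 M | 0.800 M | 70 °C | everything together at the start, the whole solution of first end groups included, so that from the start the volume is larger by 0.50 times the starting volume | 1.0 h |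
| south-east | 0.80 M (fed, over 50 min) | 0.800 M | 100 °C | the fed solution adds 0.50 times the starting volume | 1.0 h |

zeta run (percent of the first end groups charged)

| time / h | links / % | first end groups / % |
|---|---|---|
| 0.500 | 10.4 | 49.3 |
| 1.00 | 26.5 | 73.1 |
| 2.00 | 48.6 | 50.4 |
| 2.50 | 58.1 | 42.2 |
| 3.00 | 62.9 | 36.5 |
| 4.00 | 72.3 | 28.6 |

delta run (percent of the first end groups charged)

| time / min | links / % | first end groups / % |
|---|---|---|
| 5.00 | 1.4 | 8.5 |
| 15.0 | 12.6 | 17.4 |
| 25.0 | 24.5 | 24.3 |
| 40.0 | 46.1 | 34.0 |
| 60.0 | 70.7 | 28.5 |
| 80.0 | 83.9 | 14.7 |

beta run (percent of the first end groups charged)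

| time / h | links / % | first end groups / % |
|---|---|---|
| 0.833 | 14.8 | 84.0 |
| 1.33 | 23.5 | 76.5 |
| 2.00 | 31.0 | 68.4 |
| 3.00 | 39.3 | 60.0 |
| 4.00 | 43.3 | 57.6 |

(standard deviation of a reading: 1 percentage point)

- charges are per starting volume, the dose included; the dosed solution carries all of it
- percentages count the whole charge, also what has not yet gone in
- a reading or a percentage of links counts all its forms, free or not

- the flask that ends with the higher amount of links, in percent of the first end groups charged, or "neither" when 2 percentage points or less lies between them (east / south-east / neither)
- final links, as a percentage of the first end groups charged, in east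
- final links, as a percentage of the first end groups charged, in south-east

I worked with the fraction left. Second-order plots of the readings after the feed gave a rate constant of 1.88 × 10⁻⁴ M⁻¹ s⁻¹ in zeta and 2.11 × 10⁻⁴ M⁻¹ s⁻¹ in beta, with either group in excess, so I kept the second-order form and went on from the value of zeta. Delta read 7.16 × 10⁻⁴ M⁻¹ s⁻¹, which with zeta makes an activation energy of 67.3 kJ mol⁻¹. For one second-order step on equal charges the fraction left is the reciprocal of one plus N, where N is the rate constant times the diluted concentration times the time (a second-order Damköhler number); for east N is 0.512, so I reckoned east to leave 66.1% and make 33.9% links.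

For south-east, N over the whole time at 100 °C is 3.41, and my ceiling, with the charge in from the start, was 77.3%. My floor counted just the 10.0 min after the feed and gave 36.2%, already more than my 33.9% for east. A steady feed gives the charge a mean time of 35.0 min in the flask, so I committed to 66.5%, with south-east higher.

The forecast gave 35% for east and 62% for south-east, with “South-east clearly ends higher”; its south-east lay inside my bracket and lower than mine.

The flask gave 36.1% in east and 59.5% in south-east, so south-east ended higher; my east was 2.2 percentage points low and my south-east 7 points high.

    second end groups ⇌ dormant form (K = 0.219, k = 1.89 × 10⁻⁴ s⁻¹, Ea = 112 kJ mol⁻¹, ΔH = −64.0 kJ mol⁻¹)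
    first end groups + second end groups → rings, rate k2*[first end groups] as long as [second end groups] is above zero (k = 2.58 × 10⁻⁵ s⁻¹, Ea = 108 kJ mol⁻¹)
    crystals ⇌ links, rate k3*(cs3 - [links]) while solid is left; crystals form when [links] > cs3 (solubility = 0.700 M, k = 0.0173 s⁻¹)
    first end groups + second end groups → links (k = 0.00188 M⁻¹ s⁻¹, Ea = 65.0 kJ mol⁻¹)
    (constants at 100 °C)

Temperature was the main reason south-east ended above east: with the difference in temperature taken away, east run at the temperature of south-east gave 72.3% links in place of 36.1%. In my reckoning that step raised N from 0.512 to 3.41. A repeat of east at 45 °C moved N the other way, to 0.0803, which reckons to 7.43% links, and that flask gave 8.79%.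

The earlier runs and the new flask were generated by integration for an exercise.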